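**Retrosynthetic overview**

1. The target is a methylene-bridged pair. Rings A/B are a 6-butanoyl-5,7-dihydroxy-2,2-dimethyl-2H-chromene bridged at C8. Ring C is a dearomatised acetylphloroglucinol, the enol of a 2-acetylcyclohexane-1,3,5-trione, numbered C1′ (C=O), C2′ (C-acetyl), C3′ (C-OH), C4′ (quaternary: Me, geranyl; R), C5′ (C-OH), C6′ (C-CH2-ring A).
2. Key disconnection: ring C is closed last at C1′–C2′ by a Claisen condensation, in the same operation that joins C5′ to C6′. With no atom lost, this unravels the target into an achiral dihydrocoumarin (rings A/B with C6′ and C1′ held as an aryl δ-lactone on the C7 oxygen) and an (S)-3-geranyl-3,6-dimethylpyran-2,4-dione (C5′, C4′, C3′, C2′ and the acetyl group held as an enol lactone).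
3. Enabling feature: C2′ lies between three carbonyl groups (C1′, C3′ and the acetyl C=O), so C-acylation there is a thermodynamic sink. C1′ is at the carboxyl level and forms a six-membered ring with C6′, the bridge CH2, C8, C7 and the C7 oxygen, so it can be stored as an aryl lactone. Quaternary C4′ forbids aromatisation and lets the acetyl oxygen serve as the ring oxygen of a pyranone.
4. The only stereocentre (C4′) is set before the key step by palladium-catalysed asymmetric dearomative C-geranylation of 4-hydroxy-3,6-dimethyl-2-pyranone. The lactone partner comes from phloroglucinol by acylation, chromene annulation and a three-component lactone annulation.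
5. Ring order: ring A (bought) → ring B → temporary lactone ring; separately the temporary pyrandione ring; ring C last, as both temporary rings open.

Key step: step 6

Remark: ring C is a cyclic β-triketone whose enol tautomers interconvert freely, so the route delivers the equilibrium mixture of which the given SMILES is one form; 4-hydroxy-3,6-dimethyl-2H-pyran-2-one is taken as a purchasable compound.

**Step 1**
Reactants: 1 geraniol [(2E)-3,7-dimethylocta-2,6-dien-1-ol]; 2 di-tert-butyl dicarbonate
Product: 3 tert-butyl (2E)-3,7-dimethylocta-2,6-dien-1-yl carbonate (tert-butyl geranyl carbonate)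
Conditions: Boc2O (1.2 equiv), n-Bu4NHSO4 (5 mol %), 30% aq NaOH, CH2Cl2, 0 → 23 °C
Reagents that add atoms: di-tert-butyl dicarbonate (2), CC(C)(C)OC(=O)OC(=O)OC(C)(C)C
Why: Alkoxycarbonylation of a primary allylic alcohol under phase-transfer catalysis is routine and touches neither olefin, so the E geometry of the geranyl unit is carried through unchanged.

**Step 2**
Reactants: 4 4-hydroxy-3,6-dimethyl-2H-pyran-2-one; 3 tert-butyl geranyl carbonate
Product: 5 (3S)-3-[(2E)-3,7-dimethylocta-2,6-dien-1-yl]-3,6-dimethyl-2H-pyran-2,4(3H)-dione
Conditions: Pd2(dba)3·CHCl3 (2.5 mol %), DACH-phenyl bisphosphine ligand [N,N′-(trans-cyclohexane-1,2-diyl)bis(2-(diphenylphosphanyl)benzamide)] (7.5 mol %, the enantiomer that furnishes (S)-5), degassed CH2Cl2, 0 → 23 °C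
Reagents that add atoms: tert-butyl geranyl carbonate (3), CC(C)(C)OC(=O)OC/C=C(\C)CCC=C(C)C
Why: Tsuji–Trost asymmetric allylic alkylation used as a dearomative C3-allylation of a cyclic β-keto lactone enol: zerovalent palladium ionises 3 to a π-geranyl complex of divalent palladium and tert-butoxide (after loss of CO2), which deprotonates 4; the soft pyranonate should attack the unsubstituted allyl terminus through C3 (a fully substituted nucleophilic carbon avoids the tertiary terminus, and any O-geranyl ether re-ionises and funnels to the C-alkylated dione), and the chiral pocket of the ligand is expected to distinguish the lactone flank from the enolate flank of the planar nucleophile and so set the quaternary centre as S (the ligand hand that does so is to be established in the first run).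

**Step 3**
Reactants: 6 phloroglucinol (benzene-1,3,5-triol); 7 butanoyl chloride
Product: 8 1-(2,4,6-trihydroxyphenyl)butan-1-one
Conditions: AlCl3 (4.0 equiv), PhNO2, 23 → 65 °C; then ice, 2 M aq HCl
Reagents that add atoms: butanoyl chloride (7), CCCC(=O)Cl
Why: Friedel–Crafts acylation of the highly activated, symmetric ring should stop after one acyl group because the aluminium-chelated aryl ketone is deactivated; no stereocentre is formed.

**Step 4**
Reactants: 8 1-(2,4,6-trihydroxyphenyl)butan-1-one; 9 3-methylbut-2-enal
Product: 11 1-(5,7-dihydroxy-2,2-dimethyl-2H-chromen-6-yl)butan-1-one, via ortho-quinone methide 10 (not isolated)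
Conditions: ethylenediammonium diacetate (20 mol %), toluene–THF, 80 °C
Reagents that add atoms: 3-methylbut-2-enal (9), CC(C)=CC=O
Why: Knoevenagel-type condensation at a ring carbon gives ortho-quinone methide 10, whose oxa-6π electrocyclisation is expected to close ring B mainly onto the non-chelated para oxygen; the 8-acyl regioisomer is the expected by-product and is removed by chromatography; no stereocentre is formed.

**Step 5**
Reactants: 11 1-(5,7-dihydroxy-2,2-dimethyl-2H-chromen-6-yl)butan-1-one; 12 Meldrum's acid (2,2-dimethyl-1,3-dioxane-4,6-dione); 13 formaldehyde (as paraformaldehyde)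
Product: 17 chromene-fused 3,4-dihydrocoumarin [δ-lactone of 3-(6-butanoyl-5,7-dihydroxy-2,2-dimethyl-2H-chromen-8-yl)propanoic acid on the C7 oxygen], via methylene Meldrum acid 14 (not isolated), via arylmethyl Meldrum adduct 15 (not isolated), via lactone carboxylic acid 16 (not isolated)
Conditions: 12 and (CH2O)n (1.5 equiv each, premixed), Et3N (1.0 equiv), MeCN, 23 °C; then pyridine, 100 °C
Reagents that add atoms: Meldrum's acid (12), CC1(C)OC(=O)CC(=O)O1; formaldehyde (13), C=O
Why: Yonemitsu-type three-component condensation: the Michael acceptor 14 should be captured by C8, the only free ring carbon of 11, in a Friedel–Crafts conjugate addition, and on heating the neighbouring C7 hydroxyl (the pyran oxygen cannot) opens the dioxanedione with loss of acetone, after which the malonic half ester 16 decarboxylates, so the lactone regiochemistry is fixed by the substrate and no stereocentre survives.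

**Step 6**
Reactants: 17 chromene-fused 3,4-dihydrocoumarin; 5 (3S)-3-geranyl-3,6-dimethyl-2H-pyran-2,4(3H)-dione
Product: 20 target CNP0203748.1 [(4R)-2-acetyl-6-[(6-butanoyl-5,7-dihydroxy-2,2-dimethyl-2H-chromen-8-yl)methyl]-4-[(2E)-3,7-dimethylocta-2,6-dien-1-yl]-3,5-dihydroxy-4-methylcyclohexa-2,5-dien-1-one], via dilithium phenoxide enolate 18 (not isolated), via ring-opened diketonate 19 (not isolated)
Conditions: LiN(SiMe3)2 (2.05 equiv), THF, −78 °C, 30 min; then 5 (1.05 equiv), −78 → 23 °C; then 1 M aq HCl
Reagents that add atoms: (3S)-3-geranyl-3,6-dimethyl-2H-pyran-2,4(3H)-dione (5), CC1=CC(=O)[C@](C)(C/C=C(\C)CCC=C(C)C)C(=O)O1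
Why: Proposed new method: the lactone enolate carbon of 18 (future C6′) should attack the enol-lactone carbonyl C2 of 5, a vinylogous anhydride, and the adduct should collapse by expelling the ring oxygen as Z-β-diketonate 19, which unmasks the acetyl group; the diketonate carbon (future C2′) then attacks the aryl-lactone carbonyl (future C1′) in a Claisen condensation that ejects the C7 phenoxide, and the β-triketone formed is at once deprotonated, which drains the equilibria toward 20. The closest known reaction types are the crossed Claisen acylation of lactone enolates by activated esters, the Baker–Venkataraman/Dieckmann transfer of an aryl-ester acyl group to an enolate carbon, and the magnesium-methoxide recyclisation of 6-acetonyl-4-hydroxy-2-pyranones to acylphloroglucinols; what is new is their fusion into one ring-transformation cascade between two lactones. Ring C closes in a 6-(enolexo)-exo-trig acyl substitution while the pyrandione ring and the dihydrocoumarin ring both open. No stereocentre is created (C6′ ends as an enol carbon) and the quaternary centre is carried over from 5 untouched, since no bond to it is made or broken; its descriptor changes from S to R only because the CIP ranking of its two carbonyl neighbours is reversed. The step needs site selectivity on 5 (the hard lithium enolate is expected to prefer acyl carbon C2 over the β,β-disubstituted C6, and addition at the C4 ketone is reversible), C- over O-acylation (an O-acylated enol lactone is reopened by the tethered phenoxide) and Claisen over aldol closure (an aldol product cannot aromatise past quaternary C4′ and reverts). It also needs enolisation of 17 at the lactone and not at the butanoyl group, which the ortho-phenoxide formed first is expected to secure by turning that ketone into a vinylogous carboxylate.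

**Compound list**

1 | geraniol, (2E)-3,7-dimethylocta-2,6-dien-1-ol | OC/C=C(\C)CCC=C(C)C | starting material
2 | di-tert-butyl dicarbonate | CC(C)(C)OC(=O)OC(=O)OC(C)(C)C | starting material
3 | tert-butyl (2E)-3,7-dimethylocta-2,6-dien-1-yl carbonate | CC(C)(C)OC(=O)OC/C=C(\C)CCC=C(C)C | intermediate
4 | 4-hydroxy-3,6-dimethyl-2H-pyran-2-one | CC1=CC(O)=C(C)C(=O)O1 | starting material
5 | (3S)-3-[(2E)-3,7-dimethylocta-2,6-dien-1-yl]-3,6-dimethyl-2H-pyran-2,4(3H)-dione | CC1=CC(=O)[C@](C)(C/C=C(\C)CCC=C(C)C)C(=O)O1 | intermediate
6 | phloroglucinol (benzene-1,3,5-triol) | Oc1cc(O)cc(O)c1 | starting material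
7 | butanoyl chloride | CCCC(=O)Cl | starting material
8 | 1-(2,4,6-trihydroxyphenyl)butan-1-one | CCCC(=O)c1c(O)cc(O)cc1O | intermediate
9 | 3-methylbut-2-enal | CC(C)=CC=O | starting material
10 | ortho-quinone methide from 8 and 9 (3-(3-methylbut-2-enylidene) dienone, not isolated) | CCCC(=O)C1=C(O)/C(=C/C=C(C)C)C(=O)C=C1O | intermediate
11 | 1-(5,7-dihydroxy-2,2-dimethyl-2H-chromen-6-yl)butan-1-one | CCCC(=O)c1c(O)cc2OC(C)(C)C=Cc2c1O | intermediate
12 | Meldrum's acid (2,2-dimethyl-1,3-dioxane-4,6-dione) | CC1(C)OC(=O)CC(=O)O1 | starting material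
13 | formaldehyde (used as paraformaldehyde) | C=O | starting material
14 | 2,2-dimethyl-5-methylene-1,3-dioxane-4,6-dione (not isolated) | C=C1C(=O)OC(C)(C)OC1=O | intermediate
15 | 5-[(6-butanoyl-5,7-dihydroxy-2,2-dimethyl-2H-chromen-8-yl)methyl]-2,2-dimethyl-1,3-dioxane-4,6-dione (not isolated) | CCCC(=O)c1c(O)c(CC2C(=O)OC(C)(C)OC2=O)c2OC(C)(C)C=Cc2c1O | intermediate
16 | 3-carboxy derivative of lactone 17 (racemic at the lactone C3, not isolated) | CCCC(=O)c1c(O)c2C=CC(C)(C)Oc2c2CC(C(=O)O)C(=O)Oc12 | intermediate
17 | δ-lactone of 3-(6-butanoyl-5,7-dihydroxy-2,2-dimethyl-2H-chromen-8-yl)propanoic acid on the C7 oxygen (chromene-fused 3,4-dihydrocoumarin) | CCCC(=O)c1c(O)c2C=CC(C)(C)Oc2c2CCC(=O)Oc12 | intermediate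
18 | dilithium salt of 17 (C5 phenoxide and lactone enolate, not isolated) | CCCC(=O)c1c([O-])c2C=CC(C)(C)Oc2c2CC=C([O-])Oc12.[Li+].[Li+] | intermediate
19 | dilithium salt of the crossed-Claisen adduct (3-acyl lactone carrying the Z-diketonate chain, both epimers at the lactone C3, not isolated) | CCCC(=O)c1c([O-])c2C=CC(C)(C)Oc2c2CC(C(=O)[C@@](C)(C/C=C(\C)CCC=C(C)C)C(=O)/C=C(/C)[O-])C(=O)Oc12.[Li+].[Li+] | intermediate
20 | CNP0203748.1, (4R)-2-acetyl-6-[(6-butanoyl-5,7-dihydroxy-2,2-dimethyl-2H-chromen-8-yl)methyl]-4-[(2E)-3,7-dimethylocta-2,6-dien-1-yl]-3,5-dihydroxy-4-methylcyclohexa-2,5-dien-1-one | CCCC(=O)c1c(O)c2c(c(CC3=C(O)[C@@](C)(C/C=C(\C)CCC=C(C)C)C(O)=C(C(C)=O)C3=O)c1O)OC(C)(C)C=C2 | target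

**Step count and risks**

Total step count: 6. Longest linear sequence: 4 steps (steps 3, 4, 5, 6 from phloroglucinol); the other branch is steps 1, 2, 6.

The three steps most likely to fail:

Step 6 (Proposed new method). The dilithium species of 17 may enolise at the butanoyl chain or collapse to a ketene. The enolate may also add to C6 of 5 or merely deprotonate its 6-methyl group, and the closing acyl transfer may stall at the O-acylated stage. The fallback sets out from 5 and 11 and returns at 20; it separates the union from the ring closure and builds the CH2 bridge last. Compound 5 is opened by a crossed Claisen condensation with the lithium enolate of methyl acetate (LiN(i-Pr)2, THF, −78 °C, 2.2 equiv of enolate) to methyl (4S)-4-[(2E)-3,7-dimethylocta-2,6-dien-1-yl]-4-methyl-3,5,7-trioxooctanoate F1. The triketo ester is cyclised at the same C1′–C2′ bond by the magnesium-templated Claisen condensation known for 3,5,7-triketo esters (Mg(OMe)2, MeOH, reflux) to the monomer (4R)-2-acetyl-4-[(2E)-3,7-dimethylocta-2,6-dien-1-yl]-3,5-dihydroxy-4-methylcyclohexa-2,5-dien-1-one F2. Its only free ring carbon is aminomethylated with N,N-dimethylmethyleneiminium iodide (CH2Cl2, 23 °C) to the Mannich base (4R)-2-acetyl-6-[(dimethylamino)methyl]-4-[(2E)-3,7-dimethylocta-2,6-dien-1-yl]-3,5-dihydroxy-4-methylcyclohexa-2,5-dien-1-one F3. Warming F3 with 11 (toluene, 80 °C) should expel dimethylamine to the methylene trione, which C8 of 11 traps in the standard Michael route to unsymmetrical methylene-bridged acylphloroglucinols, giving 20.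

Step 2. The nearly symmetric pyranonate may be poorly differentiated in the chiral pocket. The π-geranyl intermediate may also erode the E-olefin geometry or be attacked at its branched terminus, and slow re-ionisation of the C-allyl product may lower the enantiomeric purity. The fallback sets out from 1 and returns at 5; it replaces catalytic control by an amino-acid auxiliary on an acyclic β-keto ester. Geraniol 1 is converted (PBr3, Et2O, 0 °C) to geranyl bromide F4. Ethyl 2-methyl-3-oxobutanoate is condensed with L-valine tert-butyl ester (BF3·OEt2 cat., benzene, azeotropic removal of water) to the enamino ester tert-butyl N-[(2Z)-4-ethoxy-3-methyl-4-oxobut-2-en-2-yl]-L-valinate F5. Its lithium aza-enolate (LiN(i-Pr)2, −78 °C, with toluene–HMPA or THF chosen according to the known solvent-dependent sense of this auxiliary alkylation) is alkylated with F4 to the imine of ethyl (2S)-2-geranyl-2-methyl-3-oxobutanoate with L-valine tert-butyl ester F6. Mild aqueous acid hydrolysis releases the auxiliary and gives ethyl (2S)-2-[(2E)-3,7-dimethylocta-2,6-dien-1-yl]-2-methyl-3-oxobutanoate F7. The methyl ketone of F7 is acetylated through its lithium enolate (LiN(SiMe3)2, THF, −78 °C; 1-acetylimidazole) to ethyl (2S)-2-[(2E)-3,7-dimethylocta-2,6-dien-1-yl]-2-methyl-3,5-dioxohexanoate F8. Its enol is closed onto the ester (pyridinium p-toluenesulfonate cat., toluene, 100 °C, ethanol taken up on 4 Å sieves) to rejoin the route at 5.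

Step 4. Ring B may close onto the chelated ortho oxygen (giving the 8-acyl chromene), and a second condensation may give a bis-pyran. The fallback sets out from 8 and returns at 11; it fixes the regiochemistry by placing the future pyran oxygen first. Compound 8 is O-alkylated at its most acidic, non-chelated 4-hydroxyl with 3-chloro-3-methylbut-1-yne (K2CO3, KI, acetone, 56 °C) to 1-[2,6-dihydroxy-4-(2-methylbut-3-yn-2-yloxy)phenyl]butan-1-one F9. Heating F9 (xylene, 140 °C) should trigger the aryl propargyl ether Claisen rearrangement, 1,5-hydrogen shift and oxa-6π electrocyclisation, which can only place the pyran oxygen para to the acyl group, and so gives 11.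

**Further compounds**

F1 | step 6 | methyl (4S)-4-[(2E)-3,7-dimethylocta-2,6-dien-1-yl]-4-methyl-3,5,7-trioxooctanoate | COC(=O)CC(=O)[C@@](C)(C/C=C(\C)CCC=C(C)C)C(=O)CC(C)=O
F2 | step 6 | (4R)-2-acetyl-4-[(2E)-3,7-dimethylocta-2,6-dien-1-yl]-3,5-dihydroxy-4-methylcyclohexa-2,5-dien-1-one | CC(=O)C1=C(O)[C@](C)(C/C=C(\C)CCC=C(C)C)C(O)=CC1=O
F3 | step 6 | (4R)-2-acetyl-6-[(dimethylamino)methyl]-4-[(2E)-3,7-dimethylocta-2,6-dien-1-yl]-3,5-dihydroxy-4-methylcyclohexa-2,5-dien-1-one | CC(=O)C1=C(O)[C@](C)(C/C=C(\C)CCC=C(C)C)C(O)=C(CN(C)C)C1=O
F4 | step 2 | geranyl bromide, (2E)-1-bromo-3,7-dimethylocta-2,6-diene | BrC/C=C(\C)CCC=C(C)C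
F5 | step 2 | tert-butyl N-[(2Z)-4-ethoxy-3-methyl-4-oxobut-2-en-2-yl]-L-valinate | CCOC(=O)/C(C)=C(C)\N[C@@H](C(C)C)C(=O)OC(C)(C)C
F6 | step 2 | imine of ethyl (2S)-2-geranyl-2-methyl-3-oxobutanoate with L-valine tert-butyl ester | CCOC(=O)[C@@](C)(C/C=C(\C)CCC=C(C)C)C(C)=N[C@@H](C(C)C)C(=O)OC(C)(C)C
F7 | step 2 | ethyl (2S)-2-[(2E)-3,7-dimethylocta-2,6-dien-1-yl]-2-methyl-3-oxobutanoate | CCOC(=O)[C@@](C)(C/C=C(\C)CCC=C(C)C)C(C)=O
F8 | step 2 | ethyl (2S)-2-[(2E)-3,7-dimethylocta-2,6-dien-1-yl]-2-methyl-3,5-dioxohexanoate | CCOC(=O)[C@@](C)(C/C=C(\C)CCC=C(C)C)C(=O)CC(C)=O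
F9 | step 4 | 1-[2,6-dihydroxy-4-(2-methylbut-3-yn-2-yloxy)phenyl]butan-1-one | CCCC(=O)c1c(O)cc(OC(C)(C)C#C)cc1O
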